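**Retrosynthetic overview**

- Feature (daucane numbering: C1 ring-fusion carbon with CH3, C2 CH–OAc, C3 CH2, C4 C(OH)(i-Pr), C5 ring-fusion CH, C6 CH–O-aroyl, C7 CH2, C8(CH3)=C9, C10 CH2): on the cyclopentane C1–C2–C3–C4–C5 the C4–O bond and the C5–C6 bond are cis and lie on the face of the C1 methyl group. This is the geometry of a cis-fused β-lactone O4–C6(=O)–C5–C4.
- Late disconnections: phenol allyl ether, C2 acetate, C6 aroyl ester, and the C6 carbinol (reduction of the C6 ketone directed by the free C4–OH).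
- Cycloheptene (last ring): C6–C7, by attack of a Z-allyl sulfone carbanion on the β-lactone carbonyl, which frees C4–OH.
- Cyclopentane and β-lactone (formed together): C4–C5 and O4–C6, by nucleophile-catalysed aldol-lactonisation of an open-chain 6-oxo acid.
- The oxo acid comes from a temporary cyclohexene (C4=C6; Birch reduction of carvacrol silyl ether) that fixes C1 (asymmetric Tsuji allylation) and C2 (CBS reduction). The allyl group is converted into the Z-allyl sulfone arm, then the ring is cleaved.

Key step: step 13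

Remark (assumptions): atom labels C1–C10 are the daucane labels defined above; (S)-t-BuPHOX in step 3 is assumed to induce as with the 2-methylcyclohexanone enolate, (R)-HBTM in step 13 is assumed to be the matched catalyst (isothiourea enolate model: acyl oxygen syn to sulfur, attack anti to the C2 phenyl group), and compounds 8–14 are carried as two epoxide diastereomers because both epoxide carbons become carbonyl carbons in step 11.

Abbreviations: (S)-t-BuPHOX = (S)-4-tert-butyl-2-[2-(diphenylphosphino)phenyl]-4,5-dihydrooxazole; (R)-HBTM = (2R)-2-phenyl-3,4-dihydro-2H-benzo[4,5]thiazolo[3,2-a]pyrimidine; TBS = tert-butyldimethylsilyl.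

**Route**

Step 1
Reactants: 1 carvacrol (5-isopropyl-2-methylphenol)
Product: 2 tert-butyl(5-isopropyl-2-methylphenoxy)dimethylsilane
Conditions: TBSCl, imidazole, DMF, 23 °C
Reagents that add atoms: tert-butyldimethylsilyl chloride, CC(C)(C)[Si](C)(C)Cl
Why: Phenol silylation gives an aryl silyl ether that survives dissolving-metal reduction and carries the silyl group into the enol ether needed for step 3.

Step 2
Reactants: 2 aryl silyl ether
Product: 3 tert-butyl[(5-isopropyl-2-methylcyclohexa-1,4-dien-1-yl)oxy]dimethylsilane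
Conditions: Li, NH3 (l), THF, t-BuOH, −78 to −33 °C; then solid NH4Cl
Reagents that add atoms: none
Why: Birch reduction keeps the oxygen and both alkyl groups on sp2 carbons, so the two unsubstituted ring positions 3 and 6 are protonated and the product is a regiodefined tetrasubstituted silyl enol ether (future C2–O, C1) with the isopropyl-bearing alkene (future C4=C6) in place.

Step 3
Reactants: 3 silyl dienol ether; 4 diallyl carbonate
Product: 5 (R)-6-allyl-3-isopropyl-6-methylcyclohex-3-en-1-one
Conditions: Pd2(dba)3 (2.5 mol%), (S)-t-BuPHOX (6.25 mol%), Bu4N[Ph3SiF2] (35 mol%), THF, 25 °C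
Reagents that add atoms: none
Why: Enantioselective Tsuji allylation (silyl enol ether variant): fluoride frees the enolate, which is allylated only at the methyl-bearing carbon by the (PHOX)Pd–allyl complex under neutral conditions, setting quaternary C1; the (S)-ligand should give the R ketone by analogy with 2-methylcyclohexanone enolates.

Step 4
Reactants: 5 allyl ketone
Product: 6 (1S,6R)-6-allyl-3-isopropyl-6-methylcyclohex-3-en-1-ol (OH cis to allyl)
Conditions: (R)-2-methyl-CBS-oxazaborolidine (20 mol%), catecholborane, toluene, −78 to −40 °C; aq. NaOH work-up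
Reagents that add atoms: none
Why: Corey–Bakshi–Shibata reduction: the quaternary carbon is the large and the CH2 the small ketone substituent, so the (R)-oxazaborolidine should give the S carbinol (C2) under reagent control, catecholborane leaves both alkenes alone, and the minor enantiomer of 5 ends as a diastereomer that is removed by chromatography.

Step 5
Reactants: 6 cyclohexenol
Product: 7 tert-butyl{[(1S,6R)-6-allyl-3-isopropyl-6-methylcyclohex-3-en-1-yl]oxy}dimethylsilane
Conditions: TBSOTf, 2,6-lutidine, CH2Cl2, 0 °C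
Reagents that add atoms: tert-butyldimethylsilyl triflate, CC(C)(C)[Si](C)(C)OS(=O)(=O)C(F)(F)F
Why: Silylation with the silyl triflate protects the hindered secondary alcohol next to the quaternary carbon as an ether that withstands the base, hydride, acid and fluoride-free steps up to step 17.

Step 6
Reactants: 7 silyl ether
Product: 8 tert-butyl{[(3S,4R)-4-allyl-1-isopropyl-4-methyl-7-oxabicyclo[4.1.0]heptan-3-yl]oxy}dimethylsilane (two epoxide diastereomers)
Conditions: mCPBA (1.05 equiv), NaHCO3, CH2Cl2, 0 °C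
Reagents that add atoms: 3-chloroperbenzoic acid, OOC(=O)c1cccc(Cl)c1
Why: Prilezhaev epoxidation takes the electron-rich trisubstituted ring alkene much faster than the monosubstituted allyl alkene, which masks the C4=C6 bond (later the C4 ketone and C6 acid) while the allyl group is elaborated.

Step 7
Reactants: 8 epoxide
Product: 9 2-[(3S,4S)-4-(tert-butyldimethylsilyloxy)-6-isopropyl-3-methyl-7-oxabicyclo[4.1.0]heptan-3-yl]acetaldehyde
Conditions: OsO4 (2 mol%), NaIO4, 2,6-lutidine, 1,4-dioxane/H2O, 23 °C
Reagents that add atoms: sodium periodate (oxygen source, relayed by OsO4), [Na+].[O-]I(=O)(=O)=O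
Why: Lemieux–Johnson oxidation cleaves the only remaining alkene to the C9 aldehyde, and the lutidine-buffered medium leaves the epoxide and the silyl ether intact.

Step 8
Reactants: 9 aldehyde; 10 methyl 2-[bis(2,2,2-trifluoroethoxy)phosphoryl]propanoate
Product: 11 methyl (2Z)-4-[(3R,4S)-4-(tert-butyldimethylsilyloxy)-6-isopropyl-3-methyl-7-oxabicyclo[4.1.0]heptan-3-yl]-2-methylbut-2-enoate
Conditions: KN(SiMe3)2, 18-crown-6, THF, −78 °C
Reagents that add atoms: none
Why: Still–Gennari olefination: the trifluoroethyl phosphonate with a dissociated potassium counter-ion eliminates under kinetic control to the Z enoate, placing C10 and the ester carbon (future C7) cis across C8=C9 as the seven-membered ring requires.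

Step 9
Reactants: 11 Z enoate
Product: 12 (2Z)-4-[(3R,4S)-4-(tert-butyldimethylsilyloxy)-6-isopropyl-3-methyl-7-oxabicyclo[4.1.0]heptan-3-yl]-2-methylbut-2-en-1-ol
Conditions: i-Bu2AlH (3 equiv), CH2Cl2, −78 °C; Rochelle salt work-up
Reagents that add atoms: none
Why: Hydride reduction of the enoate to the allylic alcohol at −78 °C keeps the Z geometry and does not open the hindered trisubstituted epoxide.

Step 10
Reactants: 12 Z allylic alcohol
Product: 14 tert-butyl({(3S,4R)-1-isopropyl-4-methyl-4-[(2Z)-3-methyl-4-(phenylsulfonyl)but-2-en-1-yl]-7-oxabicyclo[4.1.0]heptan-3-yl}oxy)dimethylsilane, via allylic mesylate 13 (not isolated)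
Conditions: MsCl, Et3N, CH2Cl2, −30 °C; then PhSO2Na, DMF, 23 °C
Reagents that add atoms: sodium benzenesulfinate, [Na+].[O-]S(=O)c1ccccc1
Why: Mesylation followed by SN2 displacement at the primary allylic carbon by the sulfur of the sulfinate gives the allyl sulfone with the Z geometry retained, and the weakly basic sulfinate does not touch the epoxide.

Step 11
Reactants: 14 sulfone epoxide
Product: 15 (3R,4S)-4-(tert-butyldimethylsilyloxy)-3,7-dimethyl-3-[(2Z)-3-methyl-4-(phenylsulfonyl)but-2-en-1-yl]-6-oxooctanal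
Conditions: H5IO6, THF/H2O, 0 to 23 °C
Reagents that add atoms: water, O
Why: Periodic acid hydrolyses the epoxide and cleaves the glycol in one operation, which unveils the isopropyl ketone (C4) and the aldehyde (C6) from either epoxide diastereomer without attacking the electron-poor allyl sulfone alkene.

Step 12
Reactants: 15 keto aldehyde
Product: 16 (3R,4S)-4-(tert-butyldimethylsilyloxy)-3,7-dimethyl-3-[(2Z)-3-methyl-4-(phenylsulfonyl)but-2-en-1-yl]-6-oxooctanoic acid
Conditions: NaClO2, NaH2PO4, 2-methyl-2-butene, t-BuOH/H2O, 23 °C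
Reagents that add atoms: sodium chlorite, [Na+].[O-]Cl=O
Why: Pinnick oxidation gives the acid under buffered, non-basic conditions, so the β-silyloxy ketone cannot eliminate, and 2-methyl-2-butene scavenges HOCl before it reaches the arm alkene.

Step 13
Reactants: 16 keto acid
Product: 18 (1R,2R,3S,5R)-3-(tert-butyldimethylsilyloxy)-5-isopropyl-2-methyl-2-[(2Z)-3-methyl-4-(phenylsulfonyl)but-2-en-1-yl]-6-oxabicyclo[3.2.0]heptan-7-one, via mixed sulfonic anhydride 17 (not isolated)
Conditions: TsCl (1.25 equiv), (R)-HBTM (20 mol%), LiCl, i-Pr2NEt, CH2Cl2, 23 °C, slow addition of 16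
Reagents that add atoms: none
Why: TsCl converts the acid into mixed anhydride 17, which acylates the isothiourea; i-Pr2NEt deprotonates the acylammonium at C5 to a Z ammonium enolate, C5 adds to the isopropyl ketone C4, and the tertiary aldolate closes on the acylammonium carbon C6 and releases the catalyst. The closest known reaction is the nucleophile-catalysed aldol-lactonisation of keto acids to bicyclic β-lactones, applied here to a hindered ketone and a neopentyl enolate carbon. The cyclopentane closes by a 5-(enolexo)-exo-trig aldol (C4–C5) and the β-lactone by a 4-exo-trig acyl substitution (O4–C6). C4 and C5 are set together and must be cis because a four-membered lactone can only be cis-fused; the face is controlled by C1 and C2, the acylammonium going to the side of the small C1 methyl and away from the C10 arm and the C2 silyloxy group, and the (R)-catalyst is chosen to leave the same enolate face open. The step needs enolisation at C5 in preference to the ketone α-positions and the allyl sulfone (secured by the acylammonium and the weak amine base) and facial selectivity (secured by the C1/C2 substituents and reinforced by the catalyst), while slow addition keeps the activated acid dilute against ketene dimerisation.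

Step 14
Reactants: 18 β-lactone
Product: 19 (1S,3R,3aR,8aR)-1-(tert-butyldimethylsilyloxy)-3-hydroxy-3-isopropyl-6,8a-dimethyl-5-(phenylsulfonyl)-2,3,3a,5,8,8a-hexahydroazulen-4(1H)-one (epimers at the sulfonyl carbon C7)
Conditions: LiN(SiMe3)2 (2.5 equiv), THF, −78 to −20 °C; then aq. NH4Cl
Reagents that add atoms: none
Why: Claisen-type acylation of the α-sulfonyl carbanion (C7) by the strained lactone carbonyl (C6) closes the cycloheptene in a 7-exo-trig mode and expels the C4 alkoxide; attack through C9 would give a trans-fused bicyclo[3.3.0]octanone and is disfavoured, and the product is held as its β-keto sulfone enolate, which blocks retro-aldol.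

Step 15
Reactants: 19 β-keto sulfone
Product: 20 (1S,3R,3aR,8aR)-1-(tert-butyldimethylsilyloxy)-3-hydroxy-3-isopropyl-6,8a-dimethyl-2,3,3a,5,8,8a-hexahydroazulen-4(1H)-one
Conditions: SmI2 (3 equiv), THF/MeOH, −78 °C
Reagents that add atoms: none
Why: Reductive desulfonylation of the β-keto sulfone by single-electron transfer gives a samarium dienolate, and kinetic protonation at the α-carbon C7 by methanol at −78 °C should leave the alkene at C8=C9.

Step 16
Reactants: 20 β-hydroxy ketone
Product: 21 (1S,3R,3aS,4S,8aR)-1-(tert-butyldimethylsilyloxy)-3-isopropyl-6,8a-dimethyl-1,2,3,3a,4,5,8,8a-octahydroazulene-3,4-diol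
Conditions: Me4NBH(OAc)3, MeCN/AcOH, −30 to −20 °C
Reagents that add atoms: none
Why: Saksena–Evans reduction: the C4 hydroxyl exchanges onto boron and delivers hydride intramolecularly to the face of the C6 carbonyl on which O4 lies (the angular-methyl face), so the new C6 hydroxyl is placed on the opposite face with the 6S configuration.

Step 17
Reactants: 21 diol; 22 4-(allyloxy)benzoic acid
Product: 23 (1S,3R,3aS,4S,8aR)-1-(tert-butyldimethylsilyloxy)-3-hydroxy-3-isopropyl-6,8a-dimethyl-1,2,3,3a,4,5,8,8a-octahydroazulen-4-yl 4-(allyloxy)benzoate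
Conditions: EDC·HCl, 4-(dimethylamino)pyridine, CH2Cl2, 23 to 40 °C
Reagents that add atoms: none
Why: Steglich esterification acylates the only secondary hydroxyl (C6), while the tertiary C4 hydroxyl is too hindered to react.

Step 18
Reactants: 23 silyl ether ester
Product: 24 (1S,3R,3aS,4S,8aR)-1,3-dihydroxy-3-isopropyl-6,8a-dimethyl-1,2,3,3a,4,5,8,8a-octahydroazulen-4-yl 4-(allyloxy)benzoate
Conditions: HF·pyridine, pyridine, THF, 0 to 23 °C
Reagents that add atoms: none
Why: Fluoride-mediated desilylation in a pyridine-buffered medium frees the C2 hydroxyl without base-induced acyl migration and without ionising the tertiary alcohol.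

Step 19
Reactants: 24 diol ester
Product: 25 (1S,3R,3aS,4S,8aR)-1-acetoxy-3-hydroxy-3-isopropyl-6,8a-dimethyl-1,2,3,3a,4,5,8,8a-octahydroazulen-4-yl 4-(allyloxy)benzoate
Conditions: Ac2O, pyridine, 4-(dimethylamino)pyridine (cat.), CH2Cl2, 0 to 23 °C
Reagents that add atoms: acetic anhydride, CC(=O)OC(C)=O
Why: Nucleophile-catalysed acetylation takes the secondary C2 hydroxyl, and the tertiary C4 hydroxyl does not react under these mild conditions.

Step 20
Reactants: 25 allyl-protected ester
Product: 26 target, (1S,3R,3aS,4S,8aR)-1-acetoxy-3-hydroxy-3-isopropyl-6,8a-dimethyl-1,2,3,3a,4,5,8,8a-octahydroazulen-4-yl 4-hydroxybenzoate (CNP0275279.1)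
Conditions: Pd(PPh3)4 (5 mol%), morpholine, THF, 23 °C
Reagents that add atoms: none
Why: Tsuji–Trost deallylation: zerovalent palladium ionises the aryl allyl ether and morpholine traps the allyl group, which frees the phenol without touching the two esters, the tertiary alcohol or the trisubstituted alkene.

**Compound list**

1 | carvacrol (5-isopropyl-2-methylphenol) | Cc1ccc(C(C)C)cc1O | starting material
2 | tert-butyl(5-isopropyl-2-methylphenoxy)dimethylsilane | Cc1ccc(C(C)C)cc1O[Si](C)(C)C(C)(C)C | intermediate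
3 | tert-butyl[(5-isopropyl-2-methylcyclohexa-1,4-dien-1-yl)oxy]dimethylsilane | CC1=C(O[Si](C)(C)C(C)(C)C)CC(C(C)C)=CC1 | intermediate
4 | diallyl carbonate | C=CCOC(=O)OCC=C | starting material
5 | (R)-6-allyl-3-isopropyl-6-methylcyclohex-3-en-1-one | C[C@@]1(CC=C)CC=C(C(C)C)CC1=O | intermediate
6 | (1S,6R)-6-allyl-3-isopropyl-6-methylcyclohex-3-en-1-ol (OH cis to allyl) | C[C@@]1(CC=C)CC=C(C(C)C)C[C@@H]1O | intermediate
7 | tert-butyl{[(1S,6R)-6-allyl-3-isopropyl-6-methylcyclohex-3-en-1-yl]oxy}dimethylsilane | C[C@@]1(CC=C)CC=C(C(C)C)C[C@@H]1O[Si](C)(C)C(C)(C)C | intermediate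
8 | tert-butyl{[(3S,4R)-4-allyl-1-isopropyl-4-methyl-7-oxabicyclo[4.1.0]heptan-3-yl]oxy}dimethylsilane (two epoxide diastereomers; epoxide carbons left unassigned) | C[C@@]1(CC=C)CC2OC2(C(C)C)C[C@@H]1O[Si](C)(C)C(C)(C)C | intermediate
9 | 2-[(3S,4S)-4-(tert-butyldimethylsilyloxy)-6-isopropyl-3-methyl-7-oxabicyclo[4.1.0]heptan-3-yl]acetaldehyde (configuration at the quaternary and silyloxy carbons as in 8) | C[C@@]1(CC=O)CC2OC2(C(C)C)C[C@@H]1O[Si](C)(C)C(C)(C)C | intermediate
10 | methyl 2-[bis(2,2,2-trifluoroethoxy)phosphoryl]propanoate | COC(=O)C(C)P(=O)(OCC(F)(F)F)OCC(F)(F)F | starting material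
11 | methyl (2Z)-4-[(3R,4S)-4-(tert-butyldimethylsilyloxy)-6-isopropyl-3-methyl-7-oxabicyclo[4.1.0]heptan-3-yl]-2-methylbut-2-enoate | C[C@@]1(C/C=C(C)\C(=O)OC)CC2OC2(C(C)C)C[C@@H]1O[Si](C)(C)C(C)(C)C | intermediate
12 | (2Z)-4-[(3R,4S)-4-(tert-butyldimethylsilyloxy)-6-isopropyl-3-methyl-7-oxabicyclo[4.1.0]heptan-3-yl]-2-methylbut-2-en-1-ol | C[C@@]1(C/C=C(C)\CO)CC2OC2(C(C)C)C[C@@H]1O[Si](C)(C)C(C)(C)C | intermediate
13 | (2Z)-4-[(3R,4S)-4-(tert-butyldimethylsilyloxy)-6-isopropyl-3-methyl-7-oxabicyclo[4.1.0]heptan-3-yl]-2-methylbut-2-en-1-yl methanesulfonate | C[C@@]1(C/C=C(C)\COS(C)(=O)=O)CC2OC2(C(C)C)C[C@@H]1O[Si](C)(C)C(C)(C)C | intermediate (not isolated)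
14 | tert-butyl({(3S,4R)-1-isopropyl-4-methyl-4-[(2Z)-3-methyl-4-(phenylsulfonyl)but-2-en-1-yl]-7-oxabicyclo[4.1.0]heptan-3-yl}oxy)dimethylsilane | C[C@@]1(C/C=C(C)\CS(=O)(=O)c2ccccc2)CC3OC3(C(C)C)C[C@@H]1O[Si](C)(C)C(C)(C)C | intermediate
15 | (3R,4S)-4-(tert-butyldimethylsilyloxy)-3,7-dimethyl-3-[(2Z)-3-methyl-4-(phenylsulfonyl)but-2-en-1-yl]-6-oxooctanal | O=CC[C@@](C)(C/C=C(C)\CS(=O)(=O)c1ccccc1)[C@@H](O[Si](C)(C)C(C)(C)C)CC(=O)C(C)C | intermediate
16 | (3R,4S)-4-(tert-butyldimethylsilyloxy)-3,7-dimethyl-3-[(2Z)-3-methyl-4-(phenylsulfonyl)but-2-en-1-yl]-6-oxooctanoic acid (key-step precursor) | OC(=O)C[C@@](C)(C/C=C(C)\CS(=O)(=O)c1ccccc1)[C@@H](O[Si](C)(C)C(C)(C)C)CC(=O)C(C)C | intermediate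
17 | mixed anhydride of 16 with 4-methylbenzenesulfonic acid | Cc1ccc(cc1)S(=O)(=O)OC(=O)C[C@@](C)(C/C=C(C)\CS(=O)(=O)c1ccccc1)[C@@H](O[Si](C)(C)C(C)(C)C)CC(=O)C(C)C | intermediate (not isolated)
18 | (1R,2R,3S,5R)-3-(tert-butyldimethylsilyloxy)-5-isopropyl-2-methyl-2-[(2Z)-3-methyl-4-(phenylsulfonyl)but-2-en-1-yl]-6-oxabicyclo[3.2.0]heptan-7-one (key-step product) | CC(C)(C)[Si](C)(C)O[C@H]1C[C@]2(C(C)C)OC(=O)[C@@H]2[C@@]1(C)C/C=C(C)\CS(=O)(=O)c1ccccc1 | intermediate
19 | (1S,3R,3aR,8aR)-1-(tert-butyldimethylsilyloxy)-3-hydroxy-3-isopropyl-6,8a-dimethyl-5-(phenylsulfonyl)-2,3,3a,5,8,8a-hexahydroazulen-4(1H)-one (epimers at the sulfonyl carbon, left unassigned) | CC(C)(C)[Si](C)(C)O[C@H]1C[C@@](O)(C(C)C)[C@@H]2C(=O)C(S(=O)(=O)c3ccccc3)C(C)=CC[C@@]12C | intermediate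
20 | (1S,3R,3aR,8aR)-1-(tert-butyldimethylsilyloxy)-3-hydroxy-3-isopropyl-6,8a-dimethyl-2,3,3a,5,8,8a-hexahydroazulen-4(1H)-one | CC(C)(C)[Si](C)(C)O[C@H]1C[C@@](O)(C(C)C)[C@@H]2C(=O)CC(C)=CC[C@@]12C | intermediate
21 | (1S,3R,3aS,4S,8aR)-1-(tert-butyldimethylsilyloxy)-3-isopropyl-6,8a-dimethyl-1,2,3,3a,4,5,8,8a-octahydroazulene-3,4-diol | CC(C)(C)[Si](C)(C)O[C@H]1C[C@@](O)(C(C)C)[C@@H]2[C@@H](O)CC(C)=CC[C@@]12C | intermediate
22 | 4-(allyloxy)benzoic acid | C=CCOc1ccc(cc1)C(O)=O | starting material
23 | (1S,3R,3aS,4S,8aR)-1-(tert-butyldimethylsilyloxy)-3-hydroxy-3-isopropyl-6,8a-dimethyl-1,2,3,3a,4,5,8,8a-octahydroazulen-4-yl 4-(allyloxy)benzoate | CC(C)(C)[Si](C)(C)O[C@H]1C[C@@](O)(C(C)C)[C@@H]2[C@@H](OC(=O)c3ccc(OCC=C)cc3)CC(C)=CC[C@@]12C | intermediate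
24 | (1S,3R,3aS,4S,8aR)-1,3-dihydroxy-3-isopropyl-6,8a-dimethyl-1,2,3,3a,4,5,8,8a-octahydroazulen-4-yl 4-(allyloxy)benzoate | O[C@H]1C[C@@](O)(C(C)C)[C@@H]2[C@@H](OC(=O)c3ccc(OCC=C)cc3)CC(C)=CC[C@@]12C | intermediate
25 | (1S,3R,3aS,4S,8aR)-1-acetoxy-3-hydroxy-3-isopropyl-6,8a-dimethyl-1,2,3,3a,4,5,8,8a-octahydroazulen-4-yl 4-(allyloxy)benzoate | CC(=O)O[C@H]1C[C@@](O)(C(C)C)[C@@H]2[C@@H](OC(=O)c3ccc(OCC=C)cc3)CC(C)=CC[C@@]12C | intermediate
26 | (1S,3R,3aS,4S,8aR)-1-acetoxy-3-hydroxy-3-isopropyl-6,8a-dimethyl-1,2,3,3a,4,5,8,8a-octahydroazulen-4-yl 4-hydroxybenzoate (CNP0275279.1) | CC(=O)O[C@H]1C[C@@](O)(C(C)C)[C@@H]2[C@@H](OC(=O)c3ccc(O)cc3)CC(C)=CC[C@@]12C | target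

**Step count**

Total steps: 20. Longest linear sequence: 20 steps (1 to 26).

**Steps most likely to fail**

Step 13. The aldol of the hindered ammonium enolate (neopentyl C5) onto the isopropyl ketone may be slow, so that the activated acid is lost to ketene dimerisation or symmetric anhydride formation, or the lactone closes on the face of the C10 arm.

Step 14. The carbanion is tethered on the face opposite the lactone and may not reach the lactone carbonyl on a workable trajectory, so that proton transfer from C5 with β-elimination of the lactone, or intermolecular acylation, takes over. The fallback sets out from 18 and comes back at 19. The lactone is opened with MeNH(OMe)·HCl and Me2AlCl (CH2Cl2, 0 °C) to the β-hydroxy Weinreb amide F1, whose acyl group can rotate freely. LiN(SiMe3)2 (3.2 equiv, THF, −78 to 0 °C) then gives the alkoxide/sulfone dianion, and intramolecular acylation of the carbanion by the Weinreb amide gives 19.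

Step 3. With the bulky silyl enol ether, enantioselection may be low, or regiochemical integrity may be lost by proton transfer within the enolate and isomerisation of the β,γ-unsaturated ketone. The fallback sets out from 3 and comes back at 6. MeLi (THF, 0 to 23 °C) cleaves the silyl enol ether to the lithium enolate, which is allylated with allyl bromide to the racemic ketone F2. The reagent-controlled reduction of step 4 then converts the two enantiomers into 6 and its epimer at the quaternary carbon, the (1S,6S)-alcohol F3; these are diastereomers and are separated by chromatography, a resolution that costs half of the material.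

**Further compounds**

F1 | step 14 | (1R,2R,3S,5R)-3-(tert-butyldimethylsilyloxy)-5-hydroxy-5-isopropyl-N-methoxy-N,2-dimethyl-2-[(2Z)-3-methyl-4-(phenylsulfonyl)but-2-en-1-yl]cyclopentane-1-carboxamide | CC(C)(C)[Si](C)(C)O[C@H]1C[C@@](O)(C(C)C)[C@H](C(=O)N(C)OC)[C@@]1(C)C/C=C(C)\CS(=O)(=O)c1ccccc1
F2 | step 3 | racemic 6-allyl-3-isopropyl-6-methylcyclohex-3-en-1-one | CC1(CC=C)CC=C(C(C)C)CC1=O
F3 | step 3 | (1S,6S)-6-allyl-3-isopropyl-6-methylcyclohex-3-en-1-ol | C[C@]1(CC=C)CC=C(C(C)C)C[C@@H]1O
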